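**Plan**

1. Retrosynthesis: the spiro junction is cut at C3–C4' (aldol) and then at C4–O and C15–C15' (hydration of a hetero-Diels–Alder adduct). This gives two molecules of one monomer, dehydrozaluzanin C, whose C3 ketone is traced back to the C3 methylene of dehydrocostus lactone.
2. In the monomer, ring C (C11–C12 and C12–O6, with C12 arriving as carbon monoxide) and ring B (C6–C7) are cut together. The precursor is a cis-1,2-disubstituted methylenecyclopentane with a formyl group on C5 and a C1 side chain ending in the allene C7=C11=C13, itself cut at C8–C9 and at the ring A aldol bond back to (R)-limonene oxide.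
3. Enabling feature: in each half the α-methylene-γ-butyrolactone O6–C12(=O)–C11(=C13H2)–C7 is fused to the seven-membered ring B across C6–C7. C6=O, the C7=C11 bond of an allene and CO therefore map onto it as a carbonylative [2+2+1], and the C11–C12 bond made there becomes that of both lactones of the dimer, including the one beside the spiro ketone.
4. Forward order: ring A (step 2), side chain (steps 3–8), rings B and C in one operation (step 11), C3 oxidation (steps 12–13), dihydropyran by dimerisation (step 14), its opening (step 15), spiro-cyclopentane (step 16).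
5. Stereochemistry: C1 comes from (R)-limonene; C5 from kinetic protonation anti to the C1 chain; C6 and C7 are set in the key step under control of C1/C5; C4 by α-face cycloaddition; C3 and C4' by the cis-fused, convex-face aldol.

Key step: step 11

Remark: guaiane numbering (C1–C15) is used for all intermediates, and primed locants denote the half of the dimer that carries the spiro ketone. Commercial limonene oxide is a cis/trans mixture and both isomers converge in step 1. The carbinol centre of 10–12 is a mixture that becomes sp2 in step 8. C3 of 18 and C4' of 21 are drawn as the expected epimers, and both centres are erased in the following step.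

**Step 1**
Reactants: 1 (+)-limonene 1,2-oxide
Product: 3 (3R)-6-oxo-3-(prop-1-en-2-yl)heptanal, via limonene-1,2-diol 2 (not isolated)
Conditions: H5IO6, THF/H2O, 0 °C to rt
Reagents that add atoms: water (SMILES: O)
Why: Periodic acid opens the epoxide to the glycol and cleaves it in the same flask (Malaprade cleavage), which should leave the isopropenyl group and the existing stereocentre (later C1) untouched.

**Step 2**
Reactants: 3 (3R)-6-oxo-3-(prop-1-en-2-yl)heptanal
Product: 4 (5S)-2-methyl-5-(prop-1-en-2-yl)cyclopent-1-ene-1-carbaldehyde
Conditions: piperidine (cat.), AcOH (cat.), benzene, reflux, Dean–Stark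
Reagents that add atoms: none
Why: Intramolecular aldol condensation through the enamine of the aldehyde onto the methyl ketone should close ring A as the tetrasubstituted enal; no stereocentre is formed and the existing one is not enolisable.

**Step 3**
Reactants: 4 (5S)-2-methyl-5-(prop-1-en-2-yl)cyclopent-1-ene-1-carbaldehyde
Product: 5 (5R)-5-(3-chloroprop-1-en-2-yl)-2-methylcyclopent-1-ene-1-carbaldehyde
Conditions: Ca(OCl)2, CO2 (dry ice), CH2Cl2/H2O, 0 °C
Reagents that add atoms: calcium hypochlorite (SMILES: [Ca+2].[O-]Cl.[O-]Cl)
Why: Ene-type allylic chlorination by hypochlorous acid should take place only at the electron-rich isopropenyl alkene (the enal alkene is deactivated), with loss of a methyl proton to give the 2-substituted allyl chloride that carries C9.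

**Step 4**
Reactants: 5 (5R)-5-(3-chloroprop-1-en-2-yl)-2-methylcyclopent-1-ene-1-carbaldehyde
Product: 6 (5R)-5-(3-chloroprop-1-en-2-yl)-1-(dimethoxymethyl)-2-methylcyclopent-1-ene
Conditions: HC(OMe)3, MeOH, pyridinium tosylate (cat.), rt
Reagents that add atoms: trimethyl orthoformate (SMILES: COC(OC)OC)
Why: Acid-catalysed acetalisation masks the aldehyde against the carbon nucleophiles of steps 5 and 7.

**Step 5**
Reactants: 6 (5R)-5-(3-chloroprop-1-en-2-yl)-1-(dimethoxymethyl)-2-methylcyclopent-1-ene
Product: 7 4-[(1S)-2-(dimethoxymethyl)-3-methylcyclopent-2-en-1-yl]pent-4-enenitrile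
Conditions: MeCN, n-BuLi, THF, −78 °C; then 6, −78 to 0 °C
Reagents that add atoms: acetonitrile (SMILES: CC#N)
Why: Alkylation of lithioacetonitrile by the primary allylic chloride adds C8 and C7 (direct and allylic displacement give the same product).

**Step 6**
Reactants: 7 4-[(1S)-2-(dimethoxymethyl)-3-methylcyclopent-2-en-1-yl]pent-4-enenitrile
Product: 9 4-[(1S)-2-(dimethoxymethyl)-3-methylcyclopent-2-en-1-yl]pent-4-enal, via N-diisobutylalumino aldimine 8 (not isolated)
Conditions: i-Bu2AlH, CH2Cl2, −78 °C; then H2O, silica gel, 0 °C
Reagents that add atoms: water (SMILES: O)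
Why: Partial hydride reduction of the nitrile stops at the N-aluminoimine, and its near-neutral hydrolysis should give the C7 aldehyde without cleaving the acetal.

**Step 7**
Reactants: 9 4-[(1S)-2-(dimethoxymethyl)-3-methylcyclopent-2-en-1-yl]pent-4-enal
Product: 10 6-[(1S)-2-(dimethoxymethyl)-3-methylcyclopent-2-en-1-yl]hept-6-en-1-yn-3-ol
Conditions: HC≡CMgBr, THF, −78 to 0 °C; then H2O
Reagents that add atoms: ethynylmagnesium bromide (SMILES: C#C[Mg]Br)
Why: Grignard 1,2-addition brings in C11 and C13; both carbinol epimers are carried on because C7 becomes sp2 in step 8.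

**Step 8**
Reactants: 10 6-[(1S)-2-(dimethoxymethyl)-3-methylcyclopent-2-en-1-yl]hept-6-en-1-yn-3-ol
Product: 13 (5S)-1-(dimethoxymethyl)-5-(hepta-1,5,6-trien-2-yl)-2-methylcyclopent-1-ene, via N-alkyl-N-(2-nitrobenzenesulfonyl)hydrazine 11 (not isolated), via propargylic diazene 12 (not isolated)
Conditions: PPh3, diethyl azodicarboxylate, 2-nitrobenzenesulfonylhydrazide, THF, −15 °C to rt
Reagents that add atoms: none
Why: Myers allene synthesis: Mitsunobu displacement of the propargylic alcohol by the sulfonylhydrazide, loss of sulfinic acid and retro-ene loss of N2 from the diazene should transpose the alkyne into the terminal allene C7=C11=C13 under neutral conditions.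

**Step 9**
Reactants: 13 (5S)-1-(dimethoxymethyl)-5-(hepta-1,5,6-trien-2-yl)-2-methylcyclopent-1-ene
Product: 14 (5S)-5-(hepta-1,5,6-trien-2-yl)-2-methylcyclopent-1-ene-1-carbaldehyde
Conditions: pyridinium tosylate (cat.), acetone/H2O, rt
Reagents that add atoms: water (SMILES: O)
Why: Mild acid-catalysed acetal hydrolysis frees the conjugated aldehyde, and the allene and the 1,1-disubstituted alkene should tolerate the weak acid.

**Step 10**
Reactants: 14 (5S)-5-(hepta-1,5,6-trien-2-yl)-2-methylcyclopent-1-ene-1-carbaldehyde
Product: 16 (1R,2R)-2-(hepta-1,5,6-trien-2-yl)-5-methylidenecyclopentane-1-carbaldehyde, via potassium dienolate 15 (not isolated)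
Conditions: KN(SiMe3)2, THF, −78 °C; then AcOH, −78 °C (inverse quench); used crude
Reagents that add atoms: none
Why: Kinetic deconjugation: the base removes a proton from the C15 methyl group (the only γ-position syn to the formyl group) to give the dienolate, and α-protonation at C5 from the face anti to the C1 side chain should set H5 cis to H1 and create the C4=C15 methylene.

**Step 11**
Reactants: 16 (1R,2R)-2-(hepta-1,5,6-trien-2-yl)-5-methylidenecyclopentane-1-carbaldehyde
Product: 17 dehydrocostus lactone
Conditions: Ru3(CO)12 (5 mol %), CO (10 atm), 1,4-dioxane, 100 °C, high dilution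
Reagents that add atoms: carbon monoxide (SMILES: [C-]#[O+])
Why: Proposed new method: a zerovalent ruthenium carbonyl fragment binds the C6=O group and the proximal C7=C11 π-bond of the allene side by side, oxidative cyclisation forms the C6–C7 bond and an oxaruthenacyclopentane carrying the exocyclic C11=C13 methylene, CO inserts into the Ru–C11 bond (this makes the C11–C12 bond) and C12–O6 reductive elimination releases the lactone and the catalyst. The closest known reaction type is the intramolecular allenic hetero-Pauson–Khand reaction of allenyl aldehydes with Ru3(CO)12/CO or Mo(CO)6, which gives bicyclic α-methylene-γ-butyrolactones but has been shown only for five- and six-membered carbocycles; seven-membered rings are known from the carbocyclic allenic Pauson–Khand reaction of allenynes. Ring B closes in a 7-exo-trig sense (C6 onto C7, the C7=C11 bond staying outside the ring), and ring C is the five-membered product of the formal [2+2+1] union of C6=O, C7=C11 and CO, completed by the C11–C12 and C12–O6 bonds. C6 and C7 are both set in the oxidative cyclisation: with ring A cis-fused and its C4 branch equatorial on a chair-like seven-membered transition state, the O6–Ru–C11 metallacycle can sit trans-diequatorial, which places H6 anti to H5 and H7 anti to H6 (6α-O, 7β-C11) as in the trans-lactone of the target. The step needs the proximal and not the distal allene π-bond, no reaction at the C4=C15 and C10=C14 methylenes, trans and not cis lactone fusion, and an intact C5 centre: the five-atom tether C8–C9–C10–C1–C5 delivers C6 only to C7, unactivated 1,1-disubstituted alkenes do not enter this cycle, the length of the tether removes the geometric bias for cis fusion seen with short tethers, and the medium is neutral and base-free.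

**Step 12**
Reactants: 17 dehydrocostus lactone
Product: 18 3α-hydroxydehydrocostus lactone (3-epizaluzanin C)
Conditions: SeO2 (cat.), t-BuOOH, CH2Cl2, rt
Reagents that add atoms: tert-butyl hydroperoxide (SMILES: CC(C)(C)OO), its oxygen relayed by selenium dioxide (SMILES: O=[Se]=O)
Why: Allylic hydroxylation (ene reaction, then [2,3]-sigmatropic shift of the allylseleninic acid) should occur at C3 next to the C4=C15 methylene with oxygen delivered to the convex α-face, a transformation known for this very lactone; either C3 epimer serves because step 13 removes the centre.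

**Step 13**
Reactants: 18 3α-hydroxydehydrocostus lactone (3-epizaluzanin C)
Product: 19 dehydrozaluzanin C
Conditions: Dess–Martin periodinane, CH2Cl2, rt
Reagents that add atoms: none
Why: Dess–Martin oxidation of the allylic alcohol should give the cross-conjugated α-methylene ketone without touching the methylene lactone or the ring-fusion centres.

**Step 14**
Reactants: 19 dehydrozaluzanin C (two molecules)
Product: 20 spiro-dihydropyran dimer
Conditions: 1,1'-bi-2-naphthol (substoichiometric hydrogen-bond donor), neat, 50 °C
Reagents that add atoms: none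
Why: Biomimetic hetero-Diels–Alder dimerisation: the enone O3'=C3'–C4'=C15' of one molecule adds as heterodiene to the C4=C15 methylene of the second with the regiochemistry of enone dimerisation (O3' to C4, C15' to C15), and approach to the convex α-face of ring A should set the only new stereocentre, spiro C4.

**Step 15**
Reactants: 20 spiro-dihydropyran dimer
Product: 21 seco-dimer hydroxy diketone
Conditions: 1 M HCl, THF, rt
Reagents that add atoms: water (SMILES: O)
Why: Acid-catalysed hydration of the cyclic enol ether (protonation at C4', water on C3', opening of the hemiketal) should give the C3' ketone and the C4 tertiary alcohol; the C4–O bond is never broken, so C4 keeps its configuration.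

**Step 16**
Reactants: 21 seco-dimer hydroxy diketone
Product: 22 ainsliadimer A
Conditions: DBU, CH2Cl2, rt
Reagents that add atoms: none
Why: Reversible intramolecular aldol addition (five-membered ring): the more substituted C4' enolate of the C3' ketone adds to the C3 ketone; the cis-fused bicyclo[3.3.0] junction forces the C3 hydroxyl cis to the C4 hydroxyl, and bond formation on the convex α-face of the enolate ring should set the spiro centre C4'.

**Compound list**

1 | (+)-limonene 1,2-oxide, (4R), cis/trans mixture | CC(=C)[C@@H]1CCC2(C)OC2C1 | starting material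
2 | (4R)-limonene-1,2-diol | CC(=C)[C@@H]1CCC(C)(O)C(O)C1 | intermediate (not isolated)
3 | (3R)-6-oxo-3-(prop-1-en-2-yl)heptanal | CC(=O)CC[C@H](CC=O)C(C)=C | intermediate
4 | (5S)-2-methyl-5-(prop-1-en-2-yl)cyclopent-1-ene-1-carbaldehyde | O=CC1=C(C)CC[C@H]1C(C)=C | intermediate
5 | (5R)-5-(3-chloroprop-1-en-2-yl)-2-methylcyclopent-1-ene-1-carbaldehyde (same spatial arrangement as 4) | O=CC1=C(C)CC[C@H]1C(=C)CCl | intermediate
6 | (5R)-5-(3-chloroprop-1-en-2-yl)-1-(dimethoxymethyl)-2-methylcyclopent-1-ene | COC(OC)C1=C(C)CC[C@H]1C(=C)CCl | intermediate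
7 | 4-[(1S)-2-(dimethoxymethyl)-3-methylcyclopent-2-en-1-yl]pent-4-enenitrile | COC(OC)C1=C(C)CC[C@H]1C(=C)CCC#N | intermediate
8 | N-(diisobutylalumino) aldimine of 9 | COC(OC)C1=C(C)CC[C@H]1C(=C)CCC=N[Al](CC(C)C)CC(C)C | intermediate (not isolated)
9 | 4-[(1S)-2-(dimethoxymethyl)-3-methylcyclopent-2-en-1-yl]pent-4-enal | COC(OC)C1=C(C)CC[C@H]1C(=C)CCC=O | intermediate
10 | 6-[(1S)-2-(dimethoxymethyl)-3-methylcyclopent-2-en-1-yl]hept-6-en-1-yn-3-ol (both carbinol epimers) | COC(OC)C1=C(C)CC[C@H]1C(=C)CCC(O)C#C | intermediate
11 | 1-alkyl-1-(2-nitrobenzenesulfonyl)hydrazine from 10 (nitrogen on the former carbinol carbon C7) | COC(OC)C1=C(C)CC[C@H]1C(=C)CCC(C#C)N(N)S(=O)(=O)c1ccccc1[N+](=O)[O-] | intermediate (not isolated)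
12 | propargylic monoalkyl diazene | COC(OC)C1=C(C)CC[C@H]1C(=C)CCC(C#C)N=N | intermediate (not isolated)
13 | (5S)-1-(dimethoxymethyl)-5-(hepta-1,5,6-trien-2-yl)-2-methylcyclopent-1-ene | COC(OC)C1=C(C)CC[C@H]1C(=C)CCC=C=C | intermediate
14 | (5S)-5-(hepta-1,5,6-trien-2-yl)-2-methylcyclopent-1-ene-1-carbaldehyde | O=CC1=C(C)CC[C@H]1C(=C)CCC=C=C | intermediate
15 | potassium dienolate of 14 (O–C6=C5–C4=C15) | [K+].[O-]C=C1C(=C)CC[C@H]1C(=C)CCC=C=C | intermediate (not isolated)
16 | (1R,2R)-2-(hepta-1,5,6-trien-2-yl)-5-methylidenecyclopentane-1-carbaldehyde (cis; guaiane 1α-H, 5α-H) | O=C[C@H]1C(=C)CC[C@H]1C(=C)CCC=C=C | intermediate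
17 | dehydrocostus lactone, (3aS,6aR,9aR,9bS)-3,6,9-trimethylidenedecahydroazuleno[4,5-b]furan-2(3H)-one | C=C1CC[C@H]2C(=C)CC[C@H]3C(=C)C(=O)O[C@@H]3[C@H]21 | intermediate
18 | 3α-hydroxydehydrocostus lactone (3-epizaluzanin C) | C=C1[C@H](O)C[C@H]2C(=C)CC[C@H]3C(=C)C(=O)O[C@@H]3[C@H]21 | intermediate
19 | dehydrozaluzanin C, 3-oxoguaia-4(15),10(14),11(13)-trien-12,6α-olide | C=C1C(=O)C[C@H]2C(=C)CC[C@H]3C(=C)C(=O)O[C@@H]3[C@H]21 | intermediate
20 | spiro-dihydropyran dimer: O3' bonded to C4 on the α-face, C15' bonded to C15, C3'=C4' enol ether, C3 ketone kept | C=C1C(=O)O[C@@H]2[C@@H]3[C@@H](CC(=O)[C@]34CCC5=C(O4)C[C@H]6C(=C)CC[C@H]7C(=C)C(=O)O[C@@H]7[C@H]65)C(=C)CC[C@@H]12 | intermediate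
21 | seco-dimer hydroxy diketone: 3-oxo-4α-hydroxy half joined through C15–C15' to the 3'-oxo half (C4'-H, side chain on the α-face) | C=C1C(=O)O[C@@H]2[C@@H]3[C@@H](CC(=O)[C@]3(O)CC[C@@H]4C(=O)C[C@H]5C(=C)CC[C@H]6C(=C)C(=O)O[C@@H]6[C@H]54)C(=C)CC[C@@H]12 | intermediate
22 | ainsliadimer A | C=C1C(=O)O[C@@H]2[C@@H]3[C@@H](C[C@@]4(O)[C@]3(O)CC[C@]43C(=O)C[C@H]4C(=C)CC[C@H]5C(=C)C(=O)O[C@@H]5[C@H]43)C(=C)CC[C@@H]12 | target

Total step count: 16. Longest linear sequence: 16 steps (both halves of the dimer come from the same monomer 19).

**Steps most likely to fail**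

1. Step 11 (Proposed new method). The seven-membered oxidative cyclisation may be too slow to compete with epimerisation or reconjugation of the aldehyde, or it may close the lactone with cis fusion or with the wrong aldehyde face.
 Fallback with known chemistry, setting out from 10 and coming back at 17. Alcohol 10 would be mesylated (MsCl, Et3N, CH2Cl2, −78 °C) to the propargylic mesylate F1. Acetal hydrolysis (pyridinium tosylate, acetone/H2O) would give the enal mesylate F2, and deconjugation as in step 10 the cis β,γ-unsaturated aldehyde mesylate F3. Ring B would then be closed alone by an intramolecular Nozaki–Hiyama-type Barbier propargylation (CrCl2, LiI, THF/DMA): the configurationally labile allenylchromium species adds through C7 to the C6 aldehyde in a cyclic transition state, so both C7 epimers of F3 should converge on the trans-7-ethynyl-6-hydroxy hydroazulene F4. The lactone would be closed last by palladium-catalysed cyclocarbonylation of this homopropargylic alcohol (PdCl2, SnCl2, PPh3, CO, MeCN, 75 °C), in which an alkoxycarbonyl-palladium group on O6 inserts the alkyne and so forms the same C11–C12 bond, giving 17.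

2. Step 10. Deprotonation may occur at C3 instead of C15, or the cis aldehyde may epimerise at C5 or reconjugate during quench and handling.
 Fallback setting out from 14 and coming back at 16: base-free photochemical deconjugation. Irradiation of 14 (λ ≥ 300 nm, CH2Cl2, catalytic 1,2-dimethylimidazole as proton shuttle) would give the photodienol F5 by a 1,5-hydrogen shift from the C15 methyl group, the only γ-hydrogens within reach of the excited carbonyl oxygen. Ketonisation by protonation of C5 anti to the C1 chain would then give 16.

3. Step 14. The dimerisation may show low regio- or facial selectivity, or be overtaken by carbo-Diels–Alder or oligomerisation pathways through the methylene lactones.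
 Fallback setting out from 19 (with 18 as partner) and coming back at 20: a directed cross-cycloaddition. Enone 19 would be combined with an excess of allylic alcohol 18, which has no enone and can act only as dienophile; its 3α-hydroxyl should hydrogen-bond to the enone oxygen and deliver it to the α-face of C4, giving the 3-hydroxy spiro-dihydropyran F6. Dess–Martin oxidation of the C3 alcohol would then give 20.

**Further compounds**

F1 | step 11 | 6-[(1S)-2-(dimethoxymethyl)-3-methylcyclopent-2-en-1-yl]hept-6-en-1-yn-3-yl methanesulfonate | COC(OC)C1=C(C)CC[C@H]1C(=C)CCC(OS(C)(=O)=O)C#C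
F2 | step 11 | 6-[(1S)-2-formyl-3-methylcyclopent-2-en-1-yl]hept-6-en-1-yn-3-yl methanesulfonate | O=CC1=C(C)CC[C@H]1C(=C)CCC(OS(C)(=O)=O)C#C
F3 | step 11 | 6-[(1R,2R)-2-formyl-3-methylidenecyclopentyl]hept-6-en-1-yn-3-yl methanesulfonate (cis) | O=C[C@H]1C(=C)CC[C@H]1C(=C)CCC(OS(C)(=O)=O)C#C
F4 | step 11 | 5-ethynyl-3,8-dimethylidenedecahydroazulen-4-ol (guaiane 1α-H, 5α-H, 6α-OH, 7β-ethynyl) | C=C1CC[C@H]2C(=C)CC[C@@H](C#C)[C@H](O)[C@H]21
F5 | step 10 | photodienol of 14, [(2S)-2-(hepta-1,5,6-trien-2-yl)-5-methylidenecyclopentylidene]methanol | OC=C1C(=C)CC[C@H]1C(=C)CCC=C=C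
F6 | step 14 | 3α-hydroxy analogue of 20 (C3 of the dienophile-derived half is a secondary alcohol) | C=C1C(=O)O[C@@H]2[C@@H]3[C@@H](C[C@@H](O)[C@]34CCC5=C(O4)C[C@H]6C(=C)CC[C@H]7C(=C)C(=O)O[C@@H]7[C@H]65)C(=C)CC[C@@H]12
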